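Ring B of the tetralin is disconnected at C4–C4a and C1–C2, which leads to a symmetrical benzhydryl cation and a five-carbon allylic alcohol. The plan rests on one feature of the target: C1 carries two constitutionally identical 3,4-dimethoxyphenyl groups, the arene of ring A and the pendant ring C, so C1 is not stereogenic until ring B closes. In the key step a chiral Brønsted acid joins bis(3,4-dimethoxyphenyl)methanol and tiglyl alcohol in one cationic cascade (alkylation at C2, semipinacol hydride shift, Friedel–Crafts closure at C4a, dehydration) to give cyclogalgravin. A thermodynamically controlled ionic hydrogenation then sets C3.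

Key step: step 2

Remark on numbering: tetralin numbering of the target is used throughout (C1 bears the aryl group, C2 and C3 the methyl groups, C4 is the CH2, C4a and C8a are the ring-fusion carbons; ring A is the dimethoxybenzo ring, ring B the saturated ring, ring C the pendant aryl).

Assumption: the chiral acid is used as whichever antipode delivers the 2R configuration of compound 7; one calibration run settles the choice.

Step 1
Reactants: 1 3,4-dimethoxybenzaldehyde; 2 (3,4-dimethoxyphenyl)magnesium bromide
Product: 3 bis(3,4-dimethoxyphenyl)methanol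
Conditions: THF, 0 → 23 °C; then H2O
Reagents that add atoms: none
Why: 1,2-addition of an aryl Grignard reagent to an aromatic aldehyde (Grignard reaction); the carbinol carbon carries two identical aryl groups and is not a stereocentre.

Step 2
Reactants: 3 bis(3,4-dimethoxyphenyl)methanol; 4 (E)-2-methylbut-2-en-1-ol (tiglyl alcohol, 3 equiv)
Product: 7 (1S,2R)-cyclogalgravin, via aldehyde 5 (not isolated), via tetralol 6 (not isolated)
Conditions: IDPi acid (imidodiphosphorimidate built from two 3,3′-bis[3,5-bis(trifluoromethyl)phenyl]-BINOL units, N-triflyl groups on phosphorus, 5 mol %, the enantiomer that leads to (1S,2R)-7), 5 Å MS, CHCl3, −30 → 23 °C, slow addition of 3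
Reagents that add atoms: none
Why: Proposed new method: the acid ionises 3 to the symmetrical bis(3,4-dimethoxyphenyl)methyl cation, which, ion-paired with the chiral anion that also hydrogen-bonds the hydroxyl of 4, adds to the less substituted alkene carbon (new C1–C2 bond); the β-hydroxy tertiary cation at C3 then collapses by a 1,2-hydride shift from the carbinol carbon (semipinacol step) to aldehyde 5, whose protonated carbonyl is attacked by one of the two aryl rings (new C4–C4a bond) to give tetralol 6, and ionisation of 6 with loss of the C3 proton gives the C3=C4 styrene bond. The closest known reaction types are carbocation-initiated semipinacol rearrangements of allylic alcohols, chiral counter-anion control of additions to diarylmethyl cations, and the acid-mediated cyclodehydration of 4,4-diarylbutanals to 1-aryl-1,2-dihydronaphthalenes; their combination as an enantioselective [3+3] annulation of an unbiased benzhydryl cation is new. Ring B closes by a 6-exo-trig Friedel–Crafts hydroxyalkylation. C2 is set by the chiral counter-anion in the intermolecular bond formation (C1 is not yet stereogenic there), and C1 is set under substrate control when one of the two diastereotopic aryl rings cyclises: the chair-like closure that keeps the ring-forming aryl anti to the C2 methyl places the remaining aryl and the C2 methyl both pseudo-equatorial, which is 1,2-trans. The step needs the hydride shift to outrun both capture of the C3 cation by a neighbouring arene (indane formation) and loss of the C2 proton (which would erase C2), which the oxygen lone pair beside the migrating hydride should secure, and it needs cyclisation para to the 3-methoxy group, which is preferred electronically and sterically over the position between the two substituents.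

Step 3
Reactants: 7 (1S,2R)-cyclogalgravin
Product: 8 galbulin
Conditions: CF3CO2H, Et3SiH (slow addition), CH2Cl2, −20 → 0 °C
Reagents that add atoms: none
Why: Ionic hydrogenation of a styrene (Kursanov–Parnes reduction), in which reversible protonation at C3 gives the C4 benzylic cation (stabilised by the para 7-methoxy group), so that with the silane kept at low concentration the C3-epimeric cations should equilibrate through 7 before hydride transfer and the more stable one, with the C2 and C3 methyl groups trans-diequatorial, should be reduced, setting C3 as R while C1 and C2 are untouched (the C2 descriptor changes from R to S only because the CIP priorities change).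

Compound list
1 | 3,4-dimethoxybenzaldehyde (veratraldehyde) | COc1ccc(C=O)cc1OC | starting material
2 | (3,4-dimethoxyphenyl)magnesium bromide (commercial THF solution) | COc1ccc([Mg]Br)cc1OC | starting material
3 | bis(3,4-dimethoxyphenyl)methanol | COc1ccc(C(O)c2ccc(OC)c(OC)c2)cc1OC | intermediate
4 | (E)-2-methylbut-2-en-1-ol (tiglyl alcohol) | C/C=C(\C)CO | starting material
5 | (3R)-4,4-bis(3,4-dimethoxyphenyl)-2,3-dimethylbutanal, mixture of C2 epimers (forms in the flask, not isolated) | O=CC(C)[C@H](C)C(c1ccc(OC)c(OC)c1)c1ccc(OC)c(OC)c1 | intermediate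
6 | (3R,4S)-4-(3,4-dimethoxyphenyl)-6,7-dimethoxy-2,3-dimethyl-1,2,3,4-tetrahydronaphthalen-1-ol, mixture of epimers at C1 and C2 of this name (forms in the flask, not isolated) | COc1ccc([C@H]2c3cc(OC)c(OC)cc3C(O)C(C)[C@@H]2C)cc1OC | intermediate
7 | (1S,2R)-1-(3,4-dimethoxyphenyl)-6,7-dimethoxy-2,3-dimethyl-1,2-dihydronaphthalene (cyclogalgravin, 1,2-trans) | COc1ccc([C@H]2c3cc(OC)c(OC)cc3C=C(C)[C@@H]2C)cc1OC | intermediate
8 | galbulin, (1S,2S,3R)-1-(3,4-dimethoxyphenyl)-6,7-dimethoxy-2,3-dimethyl-1,2,3,4-tetrahydronaphthalene (all-trans) | COc1ccc([C@H]2c3cc(OC)c(OC)cc3C[C@@H](C)[C@@H]2C)cc1OC | target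

Total step count: 3
Longest linear sequence: 3 steps (1 → 3 → 7 → 8)

Steps most likely to fail

1. Step 2 (Proposed new method). What may go wrong: the tertiary cation formed after the first C–C bond is captured by a neighbouring arene before the hydride shift (indane formation); the benzhydryl cation alkylates another electron-rich arene (oligomerisation); or the chiral anion discriminates the two alkene faces poorly. The fallback uses known chemistry and makes the two bonds in separate operations; it sets out from 3 and comes back to the route at 5, which is then isolated and closed to 7 in an acid step of its own. Ionic deoxygenation of 3 (Et3SiH, CF3CO2H, CH2Cl2) should give bis(3,4-dimethoxyphenyl)methane F1. N-Acylation of commercial (R)-4-phenyl-1,3-oxazolidin-2-one (n-BuLi, THF, −78 °C; then (E)-but-2-enoyl chloride) should give (4R)-3-[(E)-but-2-enoyl]-4-phenyl-1,3-oxazolidin-2-one F2. Benzylic lithiation of F1 (n-BuLi, THF), transmetalation (MgBr2·OEt2, then CuBr·SMe2) and conjugate addition to F2 should give (4R)-3-[(3S)-4,4-bis(3,4-dimethoxyphenyl)-3-methylbutanoyl]-4-phenyl-1,3-oxazolidin-2-one F3, the organocopper reagent adding anti to the phenyl group of the chelated s-cis imide. Enolate methylation (NaN(SiMe3)2, MeI, THF, −78 °C) should give (4R)-3-[(2R,3R)-4,4-bis(3,4-dimethoxyphenyl)-2,3-dimethylbutanoyl]-4-phenyl-1,3-oxazolidin-2-one F4. Reductive removal of the auxiliary (LiBH4, THF, H2O) should give (2R,3R)-4,4-bis(3,4-dimethoxyphenyl)-2,3-dimethylbutan-1-ol F5. Oxidation with Dess–Martin periodinane should give 5 as its (2R,3R) isomer, which is isolated and cyclised through 6 to 7 with p-TsOH in toluene at 80 °C, a known type of cyclodehydration.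

2. Step 3. What may go wrong: hydride transfer before the C3-epimeric benzylic cations have equilibrated, which would give the 2,3-cis epimer, or double-bond migration in the acid that scrambles C2. The fallback sets out from 7 and comes back at 8; it fixes C3 by enolate equilibration instead. Hydroboration–oxidation of 7 (BH3·SMe2, THF; then NaOH, H2O2), expected from the face opposite the C2 methyl, should give (1S,2R,3R,4S)-4-(3,4-dimethoxyphenyl)-6,7-dimethoxy-2,3-dimethyl-1,2,3,4-tetrahydronaphthalen-1-ol F6. Oxidation with Dess–Martin periodinane should give the 2,3-cis ketone (2R,3R,4S)-4-(3,4-dimethoxyphenyl)-6,7-dimethoxy-2,3-dimethyl-3,4-dihydronaphthalen-1(2H)-one F7. Epimerisation at the α-carbon (DBU, toluene, 60 °C) should give the 2,3-trans ketone (2S,3R,4S)-4-(3,4-dimethoxyphenyl)-6,7-dimethoxy-2,3-dimethyl-3,4-dihydronaphthalen-1(2H)-one F8. Ionic deoxygenation of the electron-rich aryl ketone (excess Et3SiH, CF3CO2H, 23 °C) should then give 8.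

3. Step 1. What may go wrong: loss of titre of the Grignard solution, or ionisation of the very electron-rich carbinol on acidic work-up or on silica (symmetrical ether formation). The fallback sets out from 1 and comes back at 3: rhodium-catalysed 1,2-addition of (3,4-dimethoxyphenyl)boronic acid to 1 (Rh(acac)(CO)2, t-Bu3P, DME–H2O, 80 °C) runs under neutral conditions and should give 3 directly, with a buffered work-up and chromatography on base-washed silica. It makes no new compound.

Further compounds
F1 | step 2 | bis(3,4-dimethoxyphenyl)methane | COc1ccc(Cc2ccc(OC)c(OC)c2)cc1OC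
F2 | step 2 | (4R)-3-[(E)-but-2-enoyl]-4-phenyl-1,3-oxazolidin-2-one | C/C=C/C(=O)N1[C@H](c2ccccc2)COC1=O
F3 | step 2 | (4R)-3-[(3S)-4,4-bis(3,4-dimethoxyphenyl)-3-methylbutanoyl]-4-phenyl-1,3-oxazolidin-2-one | COc1ccc(C(c2ccc(OC)c(OC)c2)[C@@H](C)CC(=O)N3[C@H](c4ccccc4)COC3=O)cc1OC
F4 | step 2 | (4R)-3-[(2R,3R)-4,4-bis(3,4-dimethoxyphenyl)-2,3-dimethylbutanoyl]-4-phenyl-1,3-oxazolidin-2-one | COc1ccc(C(c2ccc(OC)c(OC)c2)[C@@H](C)[C@@H](C)C(=O)N3[C@H](c4ccccc4)COC3=O)cc1OC
F5 | step 2 | (2R,3R)-4,4-bis(3,4-dimethoxyphenyl)-2,3-dimethylbutan-1-ol | COc1ccc(C(c2ccc(OC)c(OC)c2)[C@@H](C)[C@@H](C)CO)cc1OC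
F6 | step 3 | (1S,2R,3R,4S)-4-(3,4-dimethoxyphenyl)-6,7-dimethoxy-2,3-dimethyl-1,2,3,4-tetrahydronaphthalen-1-ol | COc1ccc([C@H]2c3cc(OC)c(OC)cc3[C@@H](O)[C@H](C)[C@@H]2C)cc1OC
F7 | step 3 | (2R,3R,4S)-4-(3,4-dimethoxyphenyl)-6,7-dimethoxy-2,3-dimethyl-3,4-dihydronaphthalen-1(2H)-one (2,3-cis) | COc1ccc([C@H]2c3cc(OC)c(OC)cc3C(=O)[C@H](C)[C@@H]2C)cc1OC
F8 | step 3 | (2S,3R,4S)-4-(3,4-dimethoxyphenyl)-6,7-dimethoxy-2,3-dimethyl-3,4-dihydronaphthalen-1(2H)-one (2,3-trans) | COc1ccc([C@H]2c3cc(OC)c(OC)cc3C(=O)[C@@H](C)[C@@H]2C)cc1OC
F0 | step 1 | none | none
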